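Disconnections: 52 ⇒ heptamethyl ether 51 (global O-demethylation) ⇒ triol 50 (O1–C2 bond of ring 1, phenol onto the anisylic carbon) ⇒ siloxyalkyne 44 + styrylcyclobutenone 9 (benzannulation of the benzo ring of unit 1); the same two cuts on the dihydrobenzofuran inside 44 lead to siloxyalkyne 23 + allylcyclobutenone 4.
Feature used: in each 2,3-dihydrobenzofuran the benzo ring is a resorcinol whose C3a (the carbon carrying C3) lies between the two oxygens C4–O and C7a–O1, while the C6 substituent (the E-styryl group in the unprimed unit, C3 of that unit in the primed one) is meta to both; a cyclobutenone/ynol ether benzannulation fixes this 1,2,3,5 pattern by connectivity (bonds C3a–C7a, C4–C5, C7–C7a).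
Stereochemistry: each C3 centre comes from an Evans syn aldol of an arylacetyl oxazolidinone with 4-methoxybenzaldehyde; the acyl carbon is then turned into the TIPS ynol ether (Corey–Fuchs olefination, then acetylide oxidation in the same flask as the rearrangement).
Remark on the chemistry: the anisylic carbinol of each dyad serves only as a leaving group whose configuration is replaced when the phenol closes the trans ring, so the syn dyad delivered by the aldol is carried (backside displacement and the free cation both give trans).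
Order of ring formation: benzo ring of the primed unit (step 11), its furan ring (step 12), benzo ring of the unprimed unit (step 23), its furan ring (step 25).
Key step: step 23

Abbreviation in names: DHB = (2S,3S)-3-(3,5-dimethoxyphenyl)-4-methoxy-2-(4-methoxyphenyl)-2,3-dihydro-1-benzofuran-6-yl; TBS = tert-butyldimethylsilyl; TIPS = triisopropylsilyl.

Step 1
Reactants: 1 3-ethoxycyclobut-2-en-1-one; 2 allylmagnesium bromide
Product: 4 3-(prop-2-en-1-yl)cyclobut-2-en-1-one, via magnesium alkoxide 3 (not isolated)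
Conditions: THF, −78 °C; then 1 M HCl, 0 °C
Reagents that add atoms: water, O
Why: 1,2-Addition of the Grignard reagent to the carbonyl of the vinylogous ester, then acid hydrolysis of the enol ether with loss of water (carbonyl transposition of the Stork–Danheiser type), should give the 3-substituted cyclobutenone.

Step 2
Reactants: 5 2,4-dimethoxybenzaldehyde
Product: 6 1-[(E)-2-iodoethenyl]-2,4-dimethoxybenzene
Conditions: CrCl2, CHI3, THF/dioxane, 0 °C → rt
Reagents that add atoms: iodoform, IC(I)I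
Why: Takai olefination of an aromatic aldehyde with the geminal dichromium reagent from iodoform should give the E vinyl iodide, because the anti-periplanar elimination runs through the less crowded adduct.

Step 3
Reactants: 6 1-[(E)-2-iodoethenyl]-2,4-dimethoxybenzene; 1 3-ethoxycyclobut-2-en-1-one
Product: 9 3-[(E)-2-(2,4-dimethoxyphenyl)ethenyl]cyclobut-2-en-1-one, via vinyllithium 7 (not isolated), via lithium alkoxide 8 (not isolated)
Conditions: t-BuLi (2 equiv), Et2O, −78 °C; then 1, −78 °C; then 0.5 M HCl, THF, 0 °C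
Reagents that add atoms: water, O
Why: Iodine–lithium exchange keeps the alkene geometry, the vinyllithium adds 1,2 to the vinylogous ester, and mild acid unmasks the dienone by the same hydrolytic carbonyl transposition as in step 1.

Step 4
Reactants: 10 (3,5-dimethoxyphenyl)acetic acid; 11 (4R)-4-benzyl-1,3-oxazolidin-2-one
Product: 13 (4R)-4-benzyl-3-[(3,5-dimethoxyphenyl)acetyl]-1,3-oxazolidin-2-one, via mixed anhydride 12 (not isolated)
Conditions: PivCl, Et3N, THF, −20 °C; then 11, LiCl, rt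
Reagents that add atoms: none
Why: N-Acylation of the oxazolidinone through the pivalic mixed anhydride with LiCl/Et3N activation is the standard entry to Evans imides.

Step 5
Reactants: 13 (4R)-4-benzyl-3-[(3,5-dimethoxyphenyl)acetyl]-1,3-oxazolidin-2-one; 14 4-methoxybenzaldehyde
Product: 16 (4R)-4-benzyl-3-[(2R,3R)-2-(3,5-dimethoxyphenyl)-3-hydroxy-3-(4-methoxyphenyl)propanoyl]-1,3-oxazolidin-2-one, via boron enolate 15 (not isolated)
Conditions: Bu2BOTf, i-Pr2NEt, CH2Cl2, −78 → 0 °C; then 14, −78 → 0 °C; then pH 7 buffer, MeOH, 30% H2O2, 0 °C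
Reagents that add atoms: none
Why: Evans syn aldol reaction, in which the Z boron enolate reacts through a Zimmerman–Traxler chair on the face away from the benzyl group of the (R)-auxiliary, sets the aryl-bearing carbon as R (the later C3 of the primed ring) and the carbinol carbon syn to it.

Step 6
Reactants: 16 syn aldol imide
Product: 17 (4R)-4-benzyl-3-[(2R,3R)-3-(TBS-oxy)-2-(3,5-dimethoxyphenyl)-3-(4-methoxyphenyl)propanoyl]-1,3-oxazolidin-2-one
Conditions: TBSOTf, 2,6-lutidine, CH2Cl2, 0 °C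
Reagents that add atoms: tert-butyldimethylsilyl triflate, CC(C)(C)[Si](C)(C)OS(=O)(=O)C(F)(F)F
Why: Silylation of the secondary alcohol with the silyl triflate and 2,6-lutidine blocks retro-aldol cleavage and keeps the anisylic oxygen as a latent leaving group.

Step 7
Reactants: 17 TBS-protected aldol imide
Product: 18 (2S,3R)-3-(TBS-oxy)-2-(3,5-dimethoxyphenyl)-3-(4-methoxyphenyl)propan-1-ol
Conditions: LiBH4, MeOH (1 equiv), THF, 0 °C
Reagents that add atoms: none
Why: Reductive cleavage of the imide with lithium borohydride attacks the exocyclic carbonyl and should give the primary alcohol with the α-aryl centre intact, the auxiliary being recovered.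

Step 8
Reactants: 18 primary alcohol
Product: 19 (2R,3R)-3-(TBS-oxy)-2-(3,5-dimethoxyphenyl)-3-(4-methoxyphenyl)propanal
Conditions: Dess–Martin periodinane, pyridine, CH2Cl2, 0 °C → rt
Reagents that add atoms: none
Why: Dess–Martin oxidation buffered with pyridine gives the aldehyde without base, so the enolisable α-aryl centre and the β-silyloxy group are kept, and the aldehyde is used crude.

Step 9
Reactants: 19 α-aryl aldehyde
Product: 20 tert-butyl{[(1R,2R)-4,4-dibromo-2-(3,5-dimethoxyphenyl)-1-(4-methoxyphenyl)but-3-en-1-yl]oxy}dimethylsilane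
Conditions: CBr4, PPh3, Zn, CH2Cl2, rt (ylide preformed); then 19, 0 °C → rt
Reagents that add atoms: carbon tetrabromide, BrC(Br)(Br)Br
Why: Corey–Fuchs dibromo-olefination with the ylide preformed from CBr4, PPh3 and zinc is a near-neutral Wittig reaction and therefore compatible with the epimerisable aldehyde.

Step 10
Reactants: 20 dibromoalkene
Product: 23 tert-butyl{[(1R,2S)-2-(3,5-dimethoxyphenyl)-1-(4-methoxyphenyl)-4-(TIPS-oxy)but-3-yn-1-yl]oxy}dimethylsilane, via lithium acetylide 21 (not isolated), via lithium ynolate 22 (not isolated)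
Conditions: n-BuLi (2.05 equiv), THF, −78 °C, 1 h; then t-BuOOLi (preformed from t-BuOOH and LiHMDS, THF, −78 °C), −78 → 0 °C; then TIPSOTf, −78 °C
Reagents that add atoms: tert-butyl hydroperoxide, CC(C)(C)OO; triisopropylsilyl triflate, CC(C)[Si](C(C)C)(C(C)C)OS(=O)(=O)C(F)(F)F
Why: The second stage of the Corey–Fuchs sequence (bromine–lithium exchange, Fritsch–Buttenberg–Wiechell rearrangement, deprotonation by the second equivalent of n-BuLi) gives the lithium acetylide directly, which lithium tert-butyl peroxide oxidises to the ynolate and the bulky silyl triflate traps on oxygen (ynolate O-silylation) as the isolable triisopropylsilyl ynol ether, with the propargylic centre untouched at low temperature and the 1-bromobutane by-product inert.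

Step 11
Reactants: 23 siloxyalkyne; 4 3-(prop-2-en-1-yl)cyclobut-2-en-1-one
Product: 28 2-[(1S,2R)-2-(TBS-oxy)-1-(3,5-dimethoxyphenyl)-2-(4-methoxyphenyl)ethyl]-5-(prop-2-en-1-yl)-3-(TIPS-oxy)phenol, via vinylketene 24 (not isolated), via vinylcyclobutenone 25 (not isolated), via dienylketene 26 (not isolated), via cyclohexadienone 27 (not isolated)
Conditions: 4 (1.3 equiv), toluene, 80 → 110 °C
Reagents that add atoms: none
Why: Danheiser benzannulation (4π opening of 4, regioselective [2+2] of the vinylketene with the ynol ether, 4π opening, 6π closure, tautomerisation) should build the resorcinol ring of the primed unit with the side chain between the two oxygens and the allyl group meta to both, without forming or touching a stereocentre.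

Step 12
Reactants: 28 benzannulation phenol
Product: 29 {[(2S,3S)-3-(3,5-dimethoxyphenyl)-2-(4-methoxyphenyl)-6-(prop-2-en-1-yl)-2,3-dihydro-1-benzofuran-4-yl]oxy}triisopropylsilane
Conditions: TFA, CH2Cl2, 0 °C
Reagents that add atoms: none
Why: Acid-mediated SN1 cycloetherification, in which trifluoroacetic acid ionises the p-methoxybenzylic silyl ether and the neighbouring free phenol closes the furan ring (5-exo), should give the trans-2,3-diaryl ring, favoured kinetically (attack anti to the C3 aryl, also the outcome of backside displacement on the syn dyad) and thermodynamically under reversible ionisation.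

Step 13
Reactants: 29 aryl TIPS ether
Product: 31 (2S,3S)-3-(3,5-dimethoxyphenyl)-4-methoxy-2-(4-methoxyphenyl)-6-(prop-2-en-1-yl)-2,3-dihydro-1-benzofuran, via ammonium phenoxide 30 (not isolated)
Conditions: TBAF, THF, 0 °C; then MeI, rt
Reagents that add atoms: iodomethane, CI
Why: Fluoride cleaves the aryl silyl ether and the ammonium phenoxide is methylated in the same flask (Williamson etherification), which brings the C4 oxygen to the protecting group of the other phenols.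

Step 14
Reactants: 31 allyl dihydrobenzofuran
Product: 32 (DHB)acetaldehyde
Conditions: OsO4 (cat.), NaIO4, 2,6-lutidine, dioxane/H2O, rt
Reagents that add atoms: osmium tetroxide, O=[Os](=O)(=O)=O (oxygen donor, regenerated by sodium periodate, [Na+].[O-]I(=O)(=O)=O)
Why: Lemieux–Johnson cleavage (catalytic dihydroxylation and periodate glycol cleavage) of the only alkene should give the arylacetaldehyde, which is carried on at once.

Step 15
Reactants: 32 (DHB)acetaldehyde
Product: 33 (DHB)acetic acid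
Conditions: NaClO2, NaH2PO4, 2-methylbut-2-ene, t-BuOH/H2O, rt
Reagents that add atoms: sodium chlorite, [Na+].[O-]Cl=O
Why: Pinnick oxidation with 2-methylbut-2-ene as hypochlorite scavenger converts the aldehyde into the arylacetic acid without chlorination of the electron-rich rings.

Step 16
Reactants: 33 (DHB)acetic acid; 11 (4R)-4-benzyl-1,3-oxazolidin-2-one
Product: 35 (4R)-4-benzyl-3-[(DHB)acetyl]-1,3-oxazolidin-2-one, via mixed anhydride 34 (not isolated)
Conditions: PivCl, Et3N, THF, −20 °C; then 11, LiCl, rt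
Reagents that add atoms: none
Why: The same mixed-anhydride N-acylation as in step 4 attaches the auxiliary for the second aldol.

Step 17
Reactants: 35 (4R)-4-benzyl-3-[(DHB)acetyl]-1,3-oxazolidin-2-one; 14 4-methoxybenzaldehyde
Product: 37 (4R)-4-benzyl-3-[(2R,3R)-2-(DHB)-3-hydroxy-3-(4-methoxyphenyl)propanoyl]-1,3-oxazolidin-2-one, via boron enolate 36 (not isolated)
Conditions: Bu2BOTf, i-Pr2NEt, CH2Cl2, −78 → 0 °C; then 14, −78 → 0 °C; then pH 7 buffer, MeOH, 30% H2O2, 0 °C
Reagents that add atoms: none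
Why: Evans syn aldol reaction under auxiliary control, as in step 5, sets the DHB-bearing carbon as R (the later C3 of the unprimed ring) independently of the remote stereocentres of the DHB group.

Step 18
Reactants: 37 syn aldol imide
Product: 38 (4R)-4-benzyl-3-[(2R,3R)-3-(TBS-oxy)-2-(DHB)-3-(4-methoxyphenyl)propanoyl]-1,3-oxazolidin-2-one
Conditions: TBSOTf, 2,6-lutidine, CH2Cl2, 0 °C
Reagents that add atoms: tert-butyldimethylsilyl triflate, CC(C)(C)[Si](C)(C)OS(=O)(=O)C(F)(F)F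
Why: Silylation with the silyl triflate and 2,6-lutidine, as in step 6, protects the carbinol against retro-aldol cleavage.

Step 19
Reactants: 38 TBS-protected aldol imide
Product: 39 (2S,3R)-3-(TBS-oxy)-2-(DHB)-3-(4-methoxyphenyl)propan-1-ol
Conditions: LiBH4, MeOH (1 equiv), THF, 0 °C
Reagents that add atoms: none
Why: Reductive cleavage of the imide with lithium borohydride, as in step 7, gives the primary alcohol and returns the auxiliary.

Step 20
Reactants: 39 primary alcohol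
Product: 40 (2R,3R)-3-(TBS-oxy)-2-(DHB)-3-(4-methoxyphenyl)propanal
Conditions: Dess–Martin periodinane, pyridine, CH2Cl2, 0 °C → rt
Reagents that add atoms: none
Why: Buffered Dess–Martin oxidation, as in step 8, gives the configurationally labile α-aryl aldehyde without base, and it is used crude.

Step 21
Reactants: 40 α-aryl aldehyde
Product: 41 tert-butyl{[(1R,2R)-4,4-dibromo-2-(DHB)-1-(4-methoxyphenyl)but-3-en-1-yl]oxy}dimethylsilane
Conditions: CBr4, PPh3, Zn, CH2Cl2, rt (ylide preformed); then 40, 0 °C → rt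
Reagents that add atoms: carbon tetrabromide, BrC(Br)(Br)Br
Why: Corey–Fuchs dibromo-olefination with the preformed ylide, as in step 9, homologates the aldehyde under near-neutral conditions.

Step 22
Reactants: 41 dibromoalkene
Product: 44 tert-butyl{[(1R,2S)-2-(DHB)-1-(4-methoxyphenyl)-4-(TIPS-oxy)but-3-yn-1-yl]oxy}dimethylsilane, via lithium acetylide 42 (not isolated), via lithium ynolate 43 (not isolated)
Conditions: n-BuLi (2.05 equiv), THF, −78 °C, 1 h; then t-BuOOLi (preformed from t-BuOOH and LiHMDS, THF, −78 °C), −78 → 0 °C; then TIPSOTf, −78 °C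
Reagents that add atoms: tert-butyl hydroperoxide, CC(C)(C)OO; triisopropylsilyl triflate, CC(C)[Si](C(C)C)(C(C)C)OS(=O)(=O)C(F)(F)F
Why: Bromine–lithium exchange and Fritsch–Buttenberg–Wiechell rearrangement (faster at −78 °C than any deprotonation of the dihydrobenzofuran), then acetylide oxidation to the ynolate and O-silylation, as in step 10, give the siloxyalkyne that carries the C3 centre, the latent C2 leaving group and the complete primed dihydrobenzofuran.

Step 23
Reactants: 44 siloxyalkyne; 9 3-[(E)-2-(2,4-dimethoxyphenyl)ethenyl]cyclobut-2-en-1-one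
Product: 49 2-[(1S,2R)-2-(TBS-oxy)-1-(DHB)-2-(4-methoxyphenyl)ethyl]-5-[(E)-2-(2,4-dimethoxyphenyl)ethenyl]-3-(TIPS-oxy)phenol, via vinylketene 45 (not isolated), via vinylcyclobutenone 46 (not isolated), via dienylketene 47 (not isolated), via cyclohexadienone 48 (not isolated)
Conditions: 9 (1.3 equiv), toluene (degassed, dark), 80 → 110 °C
Reagents that add atoms: none
Why: Heating opens cyclobutenone 9 by 4π electrocyclic cleavage to vinylketene 45, whose carbonyl carbon is attacked by the nucleophilic β-carbon of ynol ether 44 in a regioselective [2+2] cycloaddition to vinylcyclobutenone 46; 4π opening of 46 gives dienylketene 47, which closes by 6π electrocyclisation to cyclohexadienone 48 and tautomerises to phenol 49. The closest known reaction type is the Danheiser benzannulation of 3-substituted cyclobutenones with triisopropylsiloxyalkynes to 2-substituted resorcinol monosilyl ethers, rehearsed in step 11 on the simpler alkyne 23. The benzo ring of the unprimed unit is closed by the 6π electrocyclisation (C7–C7a) after the [2+2] has made C3a–C7a and C4–C5, so the ketene carbonyl becomes the C7a hydroxyl next to the side chain. No stereocentre is formed, and C3 and the carbinol carbon pass through unchanged because the conditions are neutral and thermal. The step needs regioselectivity (ketene carbon to the alkyne carbon bearing the side chain, secured by the polarisation of the ynol ether), chemoselectivity for the ynol ether over the styryl alkene (secured by its far higher reactivity towards ketenes) and retention of the E alkene (no light, no acid).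

Step 24
Reactants: 49 benzannulation phenol
Product: 50 2-[(1S,2R)-1-(DHB)-2-hydroxy-2-(4-methoxyphenyl)ethyl]-5-[(E)-2-(2,4-dimethoxyphenyl)ethenyl]benzene-1,3-diol
Conditions: TBAF, THF, 0 °C → rt
Reagents that add atoms: none
Why: Fluoride-mediated desilylation removes both silyl ethers, and the two phenolic hydroxyls that now flank the side chain are equivalent by the local symmetry of the 2-substituted 5-styrylresorcinol, so that either can close ring 1.

Step 25
Reactants: 50 triol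
Product: 51 (2S,3S)-3-(DHB)-6-[(E)-2-(2,4-dimethoxyphenyl)ethenyl]-2-(4-methoxyphenyl)-2,3-dihydro-1-benzofuran-4-ol
Conditions: TsOH·H2O (10 mol %), CH2Cl2, 0 °C
Reagents that add atoms: none
Why: Acid-catalysed SN1 cycloetherification of the free p-methoxybenzylic alcohol needs only catalytic sulfonic acid, which spares the dimethoxystilbene, and 5-exo capture of the cation by a flanking phenol should give the trans ring for the reasons given in step 12.

Step 26
Reactants: 51 heptamethyl ether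
Product: 52 CNP0186204.1
Conditions: BBr3, CH2Cl2, −78 → 0 °C; then MeOH, H2O
Reagents that add atoms: none
Why: Boron tribromide ether cleavage through aryloxyboron bromides removes all seven methyl groups, the usual last operation for permethylated stilbene oligomers, and reversible C2–O ionisation cannot scramble the rings because trans is the thermodynamic arrangement.

Compound list
1 | 3-ethoxycyclobut-2-en-1-one | CCOC1=CC(=O)C1 | starting material
2 | allylmagnesium bromide | C=CC[Mg]Br | starting material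
3 | bromomagnesium 3-ethoxy-1-(prop-2-en-1-yl)cyclobut-2-en-1-olate (racemic) | CCOC1=CC(CC=C)(O[Mg]Br)C1 | intermediate
4 | 3-(prop-2-en-1-yl)cyclobut-2-en-1-one | C=CCC1=CC(=O)C1 | intermediate
5 | 2,4-dimethoxybenzaldehyde | COc1ccc(C=O)c(OC)c1 | starting material
6 | 1-[(E)-2-iodoethenyl]-2,4-dimethoxybenzene | COc1ccc(/C=C/I)c(OC)c1 | intermediate
7 | [(E)-2-(2,4-dimethoxyphenyl)ethenyl]lithium | COc1ccc(/C=C/[Li])c(OC)c1 | intermediate
8 | lithium 1-[(E)-2-(2,4-dimethoxyphenyl)ethenyl]-3-ethoxycyclobut-2-en-1-olate (racemic) | CCOC1=CC(O[Li])(/C=C/c2ccc(OC)cc2OC)C1 | intermediate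
9 | 3-[(E)-2-(2,4-dimethoxyphenyl)ethenyl]cyclobut-2-en-1-one | O=C1C=C(/C=C/c2ccc(OC)cc2OC)C1 | intermediate
10 | (3,5-dimethoxyphenyl)acetic acid | COc1cc(CC(=O)O)cc(OC)c1 | starting material
11 | (4R)-4-benzyl-1,3-oxazolidin-2-one | O=C1N[C@H](Cc2ccccc2)CO1 | starting material
12 | (3,5-dimethoxyphenyl)acetic pivalic anhydride | COc1cc(CC(=O)OC(=O)C(C)(C)C)cc(OC)c1 | intermediate
13 | (4R)-4-benzyl-3-[(3,5-dimethoxyphenyl)acetyl]-1,3-oxazolidin-2-one | COc1cc(CC(=O)N2[C@H](Cc3ccccc3)COC2=O)cc(OC)c1 | intermediate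
14 | 4-methoxybenzaldehyde | COc1ccc(C=O)cc1 | starting material
15 | Z dibutylboron enolate of 13 | CCCCB(CCCC)O/C(=C\c1cc(OC)cc(OC)c1)N1[C@H](Cc2ccccc2)COC1=O | intermediate
16 | (4R)-4-benzyl-3-[(2R,3R)-2-(3,5-dimethoxyphenyl)-3-hydroxy-3-(4-methoxyphenyl)propanoyl]-1,3-oxazolidin-2-one | O=C([C@H](c1cc(OC)cc(OC)c1)[C@@H](O)c1ccc(OC)cc1)N1[C@H](Cc2ccccc2)COC1=O | intermediate
17 | (4R)-4-benzyl-3-[(2R,3R)-3-(TBS-oxy)-2-(3,5-dimethoxyphenyl)-3-(4-methoxyphenyl)propanoyl]-1,3-oxazolidin-2-one | O=C([C@H](c1cc(OC)cc(OC)c1)[C@@H](O[Si](C)(C)C(C)(C)C)c1ccc(OC)cc1)N1[C@H](Cc2ccccc2)COC1=O | intermediate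
18 | (2S,3R)-3-(TBS-oxy)-2-(3,5-dimethoxyphenyl)-3-(4-methoxyphenyl)propan-1-ol | OC[C@H](c1cc(OC)cc(OC)c1)[C@@H](O[Si](C)(C)C(C)(C)C)c1ccc(OC)cc1 | intermediate
19 | (2R,3R)-3-(TBS-oxy)-2-(3,5-dimethoxyphenyl)-3-(4-methoxyphenyl)propanal | O=C[C@H](c1cc(OC)cc(OC)c1)[C@@H](O[Si](C)(C)C(C)(C)C)c1ccc(OC)cc1 | intermediate
20 | tert-butyl{[(1R,2R)-4,4-dibromo-2-(3,5-dimethoxyphenyl)-1-(4-methoxyphenyl)but-3-en-1-yl]oxy}dimethylsilane | BrC(Br)=C[C@H](c1cc(OC)cc(OC)c1)[C@@H](O[Si](C)(C)C(C)(C)C)c1ccc(OC)cc1 | intermediate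
21 | [(3S,4R)-4-(TBS-oxy)-3-(3,5-dimethoxyphenyl)-4-(4-methoxyphenyl)but-1-yn-1-yl]lithium | [Li]C#C[C@H](c1cc(OC)cc(OC)c1)[C@@H](O[Si](C)(C)C(C)(C)C)c1ccc(OC)cc1 | intermediate
22 | lithium (3S,4R)-4-(TBS-oxy)-3-(3,5-dimethoxyphenyl)-4-(4-methoxyphenyl)but-1-yn-1-olate | [Li]OC#C[C@H](c1cc(OC)cc(OC)c1)[C@@H](O[Si](C)(C)C(C)(C)C)c1ccc(OC)cc1 | intermediate
23 | tert-butyl{[(1R,2S)-2-(3,5-dimethoxyphenyl)-1-(4-methoxyphenyl)-4-(TIPS-oxy)but-3-yn-1-yl]oxy}dimethylsilane | CC(C)[Si](C(C)C)(C(C)C)OC#C[C@H](c1cc(OC)cc(OC)c1)[C@@H](O[Si](C)(C)C(C)(C)C)c1ccc(OC)cc1 | intermediate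
24 | 3-methylidenehexa-1,5-dien-1-one (vinylketene from 4) | O=C=CC(=C)CC=C | intermediate
25 | 4-(penta-1,4-dien-2-yl)-3-(TIPS-oxy)cyclobut-2-en-1-one carrying the side chain of 23 at C2 (C4 epimers) | O=C1C([C@H](c2cc(OC)cc(OC)c2)[C@@H](O[Si](C)(C)C(C)(C)C)c2ccc(OC)cc2)=C(O[Si](C(C)C)(C(C)C)C(C)C)C1C(=C)CC=C | intermediate
26 | dienylketene from ring opening of 25 | O=C=C([C@H](c1cc(OC)cc(OC)c1)[C@@H](O[Si](C)(C)C(C)(C)C)c1ccc(OC)cc1)/C(O[Si](C(C)C)(C(C)C)C(C)C)=C\C(=C)CC=C | intermediate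
27 | cyclohexa-2,4-dien-1-one tautomer of 28 | O=C1CC(CC=C)=CC(O[Si](C(C)C)(C(C)C)C(C)C)=C1[C@H](c1cc(OC)cc(OC)c1)[C@@H](O[Si](C)(C)C(C)(C)C)c1ccc(OC)cc1 | intermediate
28 | 2-[(1S,2R)-2-(TBS-oxy)-1-(3,5-dimethoxyphenyl)-2-(4-methoxyphenyl)ethyl]-5-(prop-2-en-1-yl)-3-(TIPS-oxy)phenol | Oc1cc(CC=C)cc(O[Si](C(C)C)(C(C)C)C(C)C)c1[C@H](c1cc(OC)cc(OC)c1)[C@@H](O[Si](C)(C)C(C)(C)C)c1ccc(OC)cc1 | intermediate
29 | {[(2S,3S)-3-(3,5-dimethoxyphenyl)-2-(4-methoxyphenyl)-6-(prop-2-en-1-yl)-2,3-dihydro-1-benzofuran-4-yl]oxy}triisopropylsilane | C=CCc1cc(O[Si](C(C)C)(C(C)C)C(C)C)c2c(c1)O[C@H](c1ccc(OC)cc1)[C@H]2c1cc(OC)cc(OC)c1 | intermediate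
30 | tetrabutylammonium (2S,3S)-3-(3,5-dimethoxyphenyl)-2-(4-methoxyphenyl)-6-(prop-2-en-1-yl)-2,3-dihydro-1-benzofuran-4-olate | C=CCc1cc([O-])c2c(c1)O[C@H](c1ccc(OC)cc1)[C@H]2c1cc(OC)cc(OC)c1.CCCC[N+](CCCC)(CCCC)CCCC | intermediate
31 | (2S,3S)-3-(3,5-dimethoxyphenyl)-4-methoxy-2-(4-methoxyphenyl)-6-(prop-2-en-1-yl)-2,3-dihydro-1-benzofuran | C=CCc1cc(OC)c2c(c1)O[C@H](c1ccc(OC)cc1)[C@H]2c1cc(OC)cc(OC)c1 | intermediate
32 | (DHB)acetaldehyde | O=CCc1cc(OC)c2c(c1)O[C@H](c1ccc(OC)cc1)[C@H]2c1cc(OC)cc(OC)c1 | intermediate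
33 | (DHB)acetic acid | OC(=O)Cc1cc(OC)c2c(c1)O[C@H](c1ccc(OC)cc1)[C@H]2c1cc(OC)cc(OC)c1 | intermediate
34 | (DHB)acetic pivalic anhydride | CC(C)(C)C(=O)OC(=O)Cc1cc(OC)c2c(c1)O[C@H](c1ccc(OC)cc1)[C@H]2c1cc(OC)cc(OC)c1 | intermediate
35 | (4R)-4-benzyl-3-[(DHB)acetyl]-1,3-oxazolidin-2-one | O=C(Cc1cc(OC)c2c(c1)O[C@H](c1ccc(OC)cc1)[C@H]2c1cc(OC)cc(OC)c1)N1[C@H](Cc2ccccc2)COC1=O | intermediate
36 | Z dibutylboron enolate of 35 | CCCCB(CCCC)O/C(=C\c1cc(OC)c2c(c1)O[C@H](c1ccc(OC)cc1)[C@H]2c1cc(OC)cc(OC)c1)N1[C@H](Cc2ccccc2)COC1=O | intermediate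
37 | (4R)-4-benzyl-3-[(2R,3R)-2-(DHB)-3-hydroxy-3-(4-methoxyphenyl)propanoyl]-1,3-oxazolidin-2-one | O=C([C@H](c1cc(OC)c2c(c1)O[C@H](c1ccc(OC)cc1)[C@H]2c1cc(OC)cc(OC)c1)[C@@H](O)c1ccc(OC)cc1)N1[C@H](Cc2ccccc2)COC1=O | intermediate
38 | (4R)-4-benzyl-3-[(2R,3R)-3-(TBS-oxy)-2-(DHB)-3-(4-methoxyphenyl)propanoyl]-1,3-oxazolidin-2-one | O=C([C@H](c1cc(OC)c2c(c1)O[C@H](c1ccc(OC)cc1)[C@H]2c1cc(OC)cc(OC)c1)[C@@H](O[Si](C)(C)C(C)(C)C)c1ccc(OC)cc1)N1[C@H](Cc2ccccc2)COC1=O | intermediate
39 | (2S,3R)-3-(TBS-oxy)-2-(DHB)-3-(4-methoxyphenyl)propan-1-ol | OC[C@H](c1cc(OC)c2c(c1)O[C@H](c1ccc(OC)cc1)[C@H]2c1cc(OC)cc(OC)c1)[C@@H](O[Si](C)(C)C(C)(C)C)c1ccc(OC)cc1 | intermediate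
40 | (2R,3R)-3-(TBS-oxy)-2-(DHB)-3-(4-methoxyphenyl)propanal | O=C[C@H](c1cc(OC)c2c(c1)O[C@H](c1ccc(OC)cc1)[C@H]2c1cc(OC)cc(OC)c1)[C@@H](O[Si](C)(C)C(C)(C)C)c1ccc(OC)cc1 | intermediate
41 | tert-butyl{[(1R,2R)-4,4-dibromo-2-(DHB)-1-(4-methoxyphenyl)but-3-en-1-yl]oxy}dimethylsilane | BrC(Br)=C[C@H](c1cc(OC)c2c(c1)O[C@H](c1ccc(OC)cc1)[C@H]2c1cc(OC)cc(OC)c1)[C@@H](O[Si](C)(C)C(C)(C)C)c1ccc(OC)cc1 | intermediate
42 | [(3S,4R)-4-(TBS-oxy)-3-(DHB)-4-(4-methoxyphenyl)but-1-yn-1-yl]lithium | [Li]C#C[C@H](c1cc(OC)c2c(c1)O[C@H](c1ccc(OC)cc1)[C@H]2c1cc(OC)cc(OC)c1)[C@@H](O[Si](C)(C)C(C)(C)C)c1ccc(OC)cc1 | intermediate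
43 | lithium (3S,4R)-4-(TBS-oxy)-3-(DHB)-4-(4-methoxyphenyl)but-1-yn-1-olate | [Li]OC#C[C@H](c1cc(OC)c2c(c1)O[C@H](c1ccc(OC)cc1)[C@H]2c1cc(OC)cc(OC)c1)[C@@H](O[Si](C)(C)C(C)(C)C)c1ccc(OC)cc1 | intermediate
44 | tert-butyl{[(1R,2S)-2-(DHB)-1-(4-methoxyphenyl)-4-(TIPS-oxy)but-3-yn-1-yl]oxy}dimethylsilane | CC(C)[Si](C(C)C)(C(C)C)OC#C[C@H](c1cc(OC)c2c(c1)O[C@H](c1ccc(OC)cc1)[C@H]2c1cc(OC)cc(OC)c1)[C@@H](O[Si](C)(C)C(C)(C)C)c1ccc(OC)cc1 | intermediate
45 | (4E)-5-(2,4-dimethoxyphenyl)-3-methylidenepenta-1,4-dien-1-one (vinylketene from 9) | O=C=CC(=C)/C=C/c1ccc(OC)cc1OC | intermediate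
46 | 4-[(3E)-4-(2,4-dimethoxyphenyl)buta-1,3-dien-2-yl]-3-(TIPS-oxy)cyclobut-2-en-1-one carrying the side chain of 44 at C2 (C4 epimers) | O=C3C([C@H](c1cc(OC)c2c(c1)O[C@H](c1ccc(OC)cc1)[C@H]2c1cc(OC)cc(OC)c1)[C@@H](O[Si](C)(C)C(C)(C)C)c1ccc(OC)cc1)=C(O[Si](C(C)C)(C(C)C)C(C)C)C3C(=C)/C=C/c1ccc(OC)cc1OC | intermediate
47 | dienylketene from ring opening of 46 | O=C=C([C@H](c1cc(OC)c2c(c1)O[C@H](c1ccc(OC)cc1)[C@H]2c1cc(OC)cc(OC)c1)[C@@H](O[Si](C)(C)C(C)(C)C)c1ccc(OC)cc1)/C(O[Si](C(C)C)(C(C)C)C(C)C)=C\C(=C)/C=C/c1ccc(OC)cc1OC | intermediate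
48 | cyclohexa-2,4-dien-1-one tautomer of 49 | O=C1CC(/C=C/c2ccc(OC)cc2OC)=CC(O[Si](C(C)C)(C(C)C)C(C)C)=C1[C@H](c1cc(OC)c2c(c1)O[C@H](c1ccc(OC)cc1)[C@H]2c1cc(OC)cc(OC)c1)[C@@H](O[Si](C)(C)C(C)(C)C)c1ccc(OC)cc1 | intermediate
49 | 2-[(1S,2R)-2-(TBS-oxy)-1-(DHB)-2-(4-methoxyphenyl)ethyl]-5-[(E)-2-(2,4-dimethoxyphenyl)ethenyl]-3-(TIPS-oxy)phenol | Oc1cc(/C=C/c2ccc(OC)cc2OC)cc(O[Si](C(C)C)(C(C)C)C(C)C)c1[C@H](c1cc(OC)c2c(c1)O[C@H](c1ccc(OC)cc1)[C@H]2c1cc(OC)cc(OC)c1)[C@@H](O[Si](C)(C)C(C)(C)C)c1ccc(OC)cc1 | intermediate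
50 | 2-[(1S,2R)-1-(DHB)-2-hydroxy-2-(4-methoxyphenyl)ethyl]-5-[(E)-2-(2,4-dimethoxyphenyl)ethenyl]benzene-1,3-diol | Oc1cc(/C=C/c2ccc(OC)cc2OC)cc(O)c1[C@H](c1cc(OC)c2c(c1)O[C@H](c1ccc(OC)cc1)[C@H]2c1cc(OC)cc(OC)c1)[C@@H](O)c1ccc(OC)cc1 | intermediate
51 | (2S,3S)-3-(DHB)-6-[(E)-2-(2,4-dimethoxyphenyl)ethenyl]-2-(4-methoxyphenyl)-2,3-dihydro-1-benzofuran-4-ol | COc1ccc([C@H]2Oc3cc(/C=C/c4ccc(OC)cc4OC)cc(O)c3[C@@H]2c2cc(OC)c3c(c2)O[C@H](c2ccc(OC)cc2)[C@H]3c2cc(OC)cc(OC)c2)cc1 | intermediate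
52 | CNP0186204.1, (2S,3S)-6-[(E)-2-(2,4-dihydroxyphenyl)ethenyl]-3-[(2S,3S)-3-(3,5-dihydroxyphenyl)-4-hydroxy-2-(4-hydroxyphenyl)-2,3-dihydro-1-benzofuran-6-yl]-2-(4-hydroxyphenyl)-2,3-dihydro-1-benzofuran-4-ol | Oc1ccc([C@H]2Oc3cc(/C=C/c4ccc(O)cc4O)cc(O)c3[C@@H]2c2cc(O)c3c(c2)O[C@H](c2ccc(O)cc2)[C@H]3c2cc(O)cc(O)c2)cc1 | target

Total step count: 26.
Longest linear sequence: 23 steps (steps 4–26, from acid 10); steps 1 and 2–3 are side branches.

Steps most likely to fail

1. Step 23. The cross-conjugated styryl vinylketene 45 (or dienone 9 itself) may be consumed by dimerisation and oligomerisation through its electron-rich diene before the hindered, β-branched ynol ether 44 captures it. The fallback separates ring construction from stilbene construction. It sets out from 44, which is heated with the simple cyclobutenone 4 under the conditions of step 11 to give the allyl phenol F1. TBAF removes both silyl groups to give the allyl triol F2, and catalytic TsOH closes ring 1 to the 6-allyl dihydrobenzofuranol F3. Ruthenium hydride isomerisation (RuHCl(CO)(PPh3)3, toluene, 80 °C) moves the alkene into conjugation to give the E-propenyl dihydrobenzofuranol F4. Cross-metathesis of this with 2,4-dimethoxystyrene (Hoveyda–Grubbs second-generation catalyst, CH2Cl2, 40 °C) builds the E-stilbene, and the route is rejoined at 51.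

2. Step 26. The Lewis acid and the hydrogen bromide it releases may ionise the C2–O1 bonds and protonate the electron-rich stilbene, so that ring-opened, cyclised or oligomeric material forms before all seven ethers are cleaved. The fallback replaces acid cleavage by dealkylation in a Grignard melt. It sets out from 51, which is heated with excess methylmagnesium iodide without solvent at about 160 °C; this reagent demethylates resorcinol dimethyl ethers of acid-sensitive substrates through their magnesium phenoxides. Quenching with aqueous NH4Cl returns directly to 52, and no new compound is made.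

3. Step 21 (together with steps 20 and 22, and likewise steps 8–10). Aldehyde 40 may lose configuration at the α-aryl carbon by enolisation, or eliminate silanol to the conjugated enal, during oxidation and olefination, and the acetylide oxidation that follows in the same flask as the rearrangement may stall. The fallback avoids the aldehyde oxidation level and the acetylide altogether by an ester-to-ynolate homologation of the Kowalski type. It sets out from imide 38, whose ethanolysis (EtOMgBr, THF, 0 °C) gives the ethyl ester F5. Addition of LiCHBr2 (from CH2Br2 and LiTMP, THF, −78 °C) and deprotonation with LiHMDS give the dibromomethyl ketone enolate F6. n-BuLi then triggers bromine–lithium exchange and 1,2-shift of the alkyl group with retention to give lithium ynolate 43, which TIPSOTf traps; steps 19–22 are bypassed and the route is rejoined at 44.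

Further compounds
F1 | step 23 | 2-[(1S,2R)-2-(TBS-oxy)-1-(DHB)-2-(4-methoxyphenyl)ethyl]-5-(prop-2-en-1-yl)-3-(TIPS-oxy)phenol | Oc1cc(CC=C)cc(O[Si](C(C)C)(C(C)C)C(C)C)c1[C@H](c1cc(OC)c2c(c1)O[C@H](c1ccc(OC)cc1)[C@H]2c1cc(OC)cc(OC)c1)[C@@H](O[Si](C)(C)C(C)(C)C)c1ccc(OC)cc1
F2 | step 23 | 2-[(1S,2R)-1-(DHB)-2-hydroxy-2-(4-methoxyphenyl)ethyl]-5-(prop-2-en-1-yl)benzene-1,3-diol | Oc1cc(CC=C)cc(O)c1[C@H](c1cc(OC)c2c(c1)O[C@H](c1ccc(OC)cc1)[C@H]2c1cc(OC)cc(OC)c1)[C@@H](O)c1ccc(OC)cc1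
F3 | step 23 | (2S,3S)-3-(DHB)-2-(4-methoxyphenyl)-6-(prop-2-en-1-yl)-2,3-dihydro-1-benzofuran-4-ol | COc1ccc([C@H]2Oc3cc(CC=C)cc(O)c3[C@@H]2c2cc(OC)c3c(c2)O[C@H](c2ccc(OC)cc2)[C@H]3c2cc(OC)cc(OC)c2)cc1
F4 | step 23 | (2S,3S)-3-(DHB)-2-(4-methoxyphenyl)-6-[(E)-prop-1-en-1-yl]-2,3-dihydro-1-benzofuran-4-ol | COc1ccc([C@H]2Oc3cc(/C=C/C)cc(O)c3[C@@H]2c2cc(OC)c3c(c2)O[C@H](c2ccc(OC)cc2)[C@H]3c2cc(OC)cc(OC)c2)cc1
F0 | step 26 | none | none
F5 | step 21 | ethyl (2R,3R)-3-(TBS-oxy)-2-(DHB)-3-(4-methoxyphenyl)propanoate | CCOC(=O)[C@H](c1cc(OC)c2c(c1)O[C@H](c1ccc(OC)cc1)[C@H]2c1cc(OC)cc(OC)c1)[C@@H](O[Si](C)(C)C(C)(C)C)c1ccc(OC)cc1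
F6 | step 21 | lithium (3R,4R)-1,1-dibromo-4-(TBS-oxy)-3-(DHB)-4-(4-methoxyphenyl)but-1-en-2-olate | [Li]OC(=C(Br)Br)[C@H](c1cc(OC)c2c(c1)O[C@H](c1ccc(OC)cc1)[C@H]2c1cc(OC)cc(OC)c1)[C@@H](O[Si](C)(C)C(C)(C)C)c1ccc(OC)cc1
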